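All runs stem from a simulated flask with constants of no real substance; the scatter is artificial.

The small charge of the spring run, 0.050 M of substrate, already failed to add up: at 10.0 min, substrate and target came to 89.0% of the charge. The target column counts idle adduct and product in the second phase, so nothing needs adding to it. The summer run, at 0.20 M, came to 88.0%.

| flask | substrate | reagent in the second phase | remark | time | volume of the second phase over the first |
|---|---|---|---|---|---|
| spring | 0.050 M | 1.5 equiv | run made earlier |  |  |
| summer | 0.20 M | 1.5 equiv | run made earlier |  |  |
| flask | 0.10 M | 1.50 equiv |  | 15 min | 2.0 |

| run | time / min | target / % | idle adduct / % | substrate / % |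
|---|---|---|---|---|
| spring | 1.33 | 10 | 3 | 89 |
| spring | 2.50 | 23 | 2 | 78 |
| spring | 4.00 | 42 | 2 | 55 |
| spring | 5.00 | 47 | 2 | 51 |
| spring | 6.00 | 54 | 2 | 40 |
| spring | 8.00 | 62 | 5 | 30 |
| spring | 10.0 | 69 | 5 | 20 |
| summer | 0.500 | 5 | 0 | 95 |
| summer | 1.33 | 25 | 6 | 77 |
| summer | 2.50 | 45 | 10 | 56 |
| summer | 4.00 | 61 | 9 | 32 |
| summer | 5.00 | 70 | 7 | 24 |
| summer | 8.00 | 82 | 7 | 7 |
| summer | 10.0 | 84 | 9 | 4 |

(each reading ± 1.5 percentage points)

- what is said of target includes product in the second phase and idle adduct
- in the second phase: reagent in the second phase, product in the second phase; everything else is in the first
- charges count per volume of the first phase; a concentration in a rate is the amount of a species over the volume of its own phase; every rate counts per litre of the first phase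
- the earlier runs hold the two phases in the same ratio of volumes as the flask asked about

* how much target and product in the second phase and idle adduct together there is at 15 min, in percent of the substrate charged
* part of the substrate charged that has reacted at 15 min

I called the mass-balance deficit, averaged over the two runs and divided by the time, the leak: 0.0115 min⁻¹ of the charge. I doubted a straight line, since a loss from target ought to grow with target. But the summer target stood at 84% against 69% in spring, while the two deficits differed by 1 percentage point, less than the 1.5 points scatter of one reading. I also doubted a single pair of readings, but those at 8.00 min gave 0.0119 min⁻¹.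

The flask's charge is the geometric mean of the two earlier charges, so I took the geometric mean of the substrate left at 10.0 min, 8.94%. Continuing that decay to 15 min left 2.67%. My reckoning for the flask was therefore cv 97.3% and y 80.1%.

The forecast gave 96.5% and 91%, on this reading of the columns: “I read y as the target column plus the idle adduct”. We agreed on cv and parted on y.

The flask gave cv 96.7% and y 80.1%, 11 points below the forecast.

    reagent in the reaction phase ⇌ reagent in the second phase, rate k1*([reagent in the reaction phase] - [reagent in the second phase]/K1) per volume of the first phase (partition coefficient = 0.351, kL = 0.219 min⁻¹)
    substrate + reagent in the reaction phase → target (k = 8.07 M⁻¹ min⁻¹)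
    target ⇌ product in the second phase, rate k3*([target] - [product in the second phase]/K3) per volume of the first phase (partition coefficient = 2.90, kL = 0.342 min⁻¹)
    target → decomposed product (k = 0.0589 min⁻¹)
    reagent in the reaction phase + target ⇌ idle adduct, settled at all times (K = 8.90 M⁻¹)

In the flask, half of the turnover up to 15 min was done by 2.10 min on the reagent's way across, by 3.34 min on the path from substrate to target, and by 5.62 min on target's way across, while reagent in the reaction phase stood at 0.0274 M at 1.50 min, 0.0297 M at 7.50 min and 0.0284 M at 15.0 min. Meanwhile decomposed product rose to 8.87% at 7.50 min and 16.6% at 15.0 min, where the leak had said 17.2%. Read at 6.0 min, the same flask gets 6.90% from the leak; computed, it holds 6.73% decomposed product, with y 66.3%.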